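The lactone O1–C5H2 bond is cut back to a ketone. Without the C3 benzyl group, C4 of the butyrolactone lies between two CH2 arms (C3 and C5), so the ring maps onto a mirror-symmetric 3-(arylmethyl)cyclobutanone, made from eugenol and dichloroketene. A catalytic enantioselective Baeyer–Villiger oxidation inserts oxygen into one of the two enantiotopic C(=O)–CH2 bonds of this four-membered ring, a temporary ring absent from the target. In one operation it forms the O1–C5 bond, the five-membered lactone and the C4 stereocentre. C4 then directs trans benzylation at C3, and an Evans syn glycolate aldol on the freed phenol installs the (7R,8R) arylglycerol ether.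

Key step: step 4

Remark: the target is read as the (3R,4R)-trans lactone with a (7R,8R) (threo) side chain; compounds 1, 7, 12 and 14 are taken as catalogue compounds; in step 4 the ligand enantiomer that delivers the R lactone is meant, which a test run would have to establish, as the sense of induction for this ligand is not predicted here.

Lactone numbering used throughout: O1, C2 (C=O), C3, C4, C5 (OCH2). Side chain: C7 (benzylic CHOH), C8 (CH–OAr), C9 (CH2OH).

Step 1
Reactants: 1 eugenol (4-allyl-2-methoxyphenol)
Product: 2 tert-butyl(4-allyl-2-methoxyphenoxy)dimethylsilane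
Conditions: TBSCl, imidazole, DMF, rt
Reagents that add atoms: TBSCl, C[Si](C)(Cl)C(C)(C)C
Why: Imidazole-mediated silyl ether formation masks the phenol before the acid chloride, peracid and enolate steps; no stereocentre is involved.

Step 2
Reactants: 2 tert-butyl(4-allyl-2-methoxyphenoxy)dimethylsilane
Product: 3 rac-2,2-dichloro-3-[4-(tert-butyldimethylsilyloxy)-3-methoxybenzyl]cyclobutan-1-one
Conditions: Cl3CCOCl, Zn(Cu), POCl3, Et2O, reflux
Reagents that add atoms: trichloroacetyl chloride, ClC(=O)C(Cl)(Cl)Cl
Why: Dichloroketene generated in the flask should undergo thermal [2+2] cycloaddition with the terminal alkene, its carbonyl carbon bonding to the terminal CH2; the single stereocentre is racemic and is erased in step 3.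

Step 3
Reactants: 3 rac-2,2-dichloro-3-[4-(tert-butyldimethylsilyloxy)-3-methoxybenzyl]cyclobutan-1-one
Product: 4 3-[4-(tert-butyldimethylsilyloxy)-3-methoxybenzyl]cyclobutan-1-one (achiral, mirror-symmetric)
Conditions: Zn dust, AcOH, rt
Reagents that add atoms: none
Why: Zinc reduction of the α,α-dichloro ketone through zinc enolates should give the symmetric ketone; the aryl silyl ether tolerates acetic acid at room temperature.

Step 4
Reactants: 4 3-[4-(tert-butyldimethylsilyloxy)-3-methoxybenzyl]cyclobutan-1-one
Product: 6 (R)-4-[4-(tert-butyldimethylsilyloxy)-3-methoxybenzyl]dihydrofuran-2(3H)-one, via Criegee peroxyhemiketal 5 (not isolated)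
Conditions: Sc(OTf)3 (5 mol%), chiral amino-acid-derived N,N'-dioxide bis(2,6-diisopropylanilide) ligand (6 mol%), m-CPBA (1.2 equiv), EtOAc, −20 °C
Reagents that add atoms: mCPBA, O=C(OO)c1cccc(Cl)c1
Why: The scandium-bound ketone should add mCPBA to give Criegee adduct 5, in which the CH2 group held antiperiplanar to the O–O bond migrates from carbon to oxygen with loss of 3-chlorobenzoate, so the O1–C5H2 bond of the lactone is made in the bond shift itself. The closest known reaction type is the catalytic asymmetric Baeyer–Villiger desymmetrisation of 3-substituted cyclobutanones. The five-membered lactone is closed by ring expansion (a 1,2-shift that inserts one oxygen into the four-membered ring), not by an exo or endo cyclisation, and relief of cyclobutanone strain should drive it at low temperature. The new stereocentre C4 of the lactone arises because the two arms of the formerly mirror-symmetric ring become different; it is controlled by the chiral ligand sphere on scandium, which fixes the conformation of 5 and so decides which enantiotopic CH2 is antiperiplanar. The only selectivity needed is between the two enantiotopic α-CH2 groups of ketone 4; both are primary and give the same constitution, so there is no regiochemical question, and the alkene-free, silyl-capped arene should be inert to the peracid at −20 °C.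

Step 5
Reactants: 7 4-benzyloxy-3-methoxybenzyl alcohol
Product: 8 4-benzyloxy-3-methoxybenzyl bromide
Conditions: PBr3, Et2O, 0 °C; used directly
Reagents that add atoms: phosphorus tribromide, BrP(Br)Br
Why: Bromination of an electron-rich benzylic alcohol through its phosphite ester is a standard substitution; the labile bromide is used without storage.

Step 6
Reactants: 6 (R)-4-[4-(tert-butyldimethylsilyloxy)-3-methoxybenzyl]dihydrofuran-2(3H)-one; 8 4-benzyloxy-3-methoxybenzyl bromide
Product: 10 (3R,4R)-3-(4-benzyloxy-3-methoxybenzyl)-4-[4-(tert-butyldimethylsilyloxy)-3-methoxybenzyl]dihydrofuran-2(3H)-one, via lithium enolate 9 (not isolated)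
Conditions: LiHMDS, THF, −78 °C; then 8, DMPU, −78 to −40 °C
Reagents that add atoms: LiHMDS, [Li]N([Si](C)(C)C)[Si](C)(C)C (lithium is carried only in intermediate 9; nothing from it remains in 10)
Why: Diastereoselective α-alkylation of a β-substituted γ-butyrolactone enolate: the bromide should approach the face of enolate 9 anti to the C4 benzyl group, setting C3 as R (trans), which is also the thermodynamically preferred isomer.

Step 7
Reactants: 10 (3R,4R)-3-(4-benzyloxy-3-methoxybenzyl)-4-[4-(tert-butyldimethylsilyloxy)-3-methoxybenzyl]dihydrofuran-2(3H)-one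
Product: 11 (3R,4R)-3-(4-benzyloxy-3-methoxybenzyl)-4-(4-hydroxy-3-methoxybenzyl)dihydrofuran-2(3H)-one
Conditions: TBAF, AcOH, THF, 0 °C
Reagents that add atoms: none
Why: Buffered fluoride cleavage of the aryl silyl ether should free only the phenol on the C4 benzyl ring; the benzyl ether and lactone are untouched and the trans lactone cannot epimerise to a more stable isomer.

Step 8
Reactants: 11 (3R,4R)-3-(4-benzyloxy-3-methoxybenzyl)-4-(4-hydroxy-3-methoxybenzyl)dihydrofuran-2(3H)-one; 12 (S)-4-benzyl-3-(chloroacetyl)oxazolidin-2-one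
Product: 13 (S)-4-benzyl-3-(aryloxyacetyl)oxazolidin-2-one, aryl = 2-methoxy-4-{[(3R,4R)-4-(4-benzyloxy-3-methoxybenzyl)-5-oxotetrahydrofuran-3-yl]methyl}phenyl
Conditions: K2CO3, NaI (cat.), acetone, rt
Reagents that add atoms: none
Why: Williamson etherification with Finkelstein assistance: the phenoxide should displace halide from the strongly activated α-halo imide faster than it attacks a carbonyl group; no stereocentre is touched.

Step 9
Reactants: 13 the (S)-4-benzyl-3-(aryloxyacetyl)oxazolidin-2-one from step 8; 14 4-benzyloxy-3-methoxybenzaldehyde (O-benzylvanillin)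
Product: 17 (S)-4-benzyl-3-[(2S,3R)-2-aryloxy-3-(4-benzyloxy-3-methoxyphenyl)-3-hydroxypropanoyl]oxazolidin-2-one (aryl as in 13), via boron Z-enolate 15 (not isolated), via boron aldolate 16 (not isolated)
Conditions: Bu2BOTf, i-Pr2NEt, CH2Cl2, −78 to 0 °C; 14, −78 to 0 °C; then pH 7 buffer, MeOH, 30% H2O2, 0 °C
Reagents that add atoms: dibutylboron triflate, CCCCB(CCCC)OS(=O)(=O)C(F)(F)F (boron and butyl groups are carried only in intermediates 15 and 16; nothing from it remains in 17)
Why: Evans syn aldol of a glycolate imide: Z-enolate 15 should react through a chair Zimmerman–Traxler transition state on the face away from the auxiliary benzyl group, giving the syn adduct whose two new centres become C8 and C7, both R after step 10; the imide is enolised in preference to the less acidic lactone.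

Step 10
Reactants: 17 the syn aldol adduct from step 9
Product: 18 (3R,4R)-3-(4-benzyloxy-3-methoxybenzyl)-4-(4-{[(1R,2R)-1-(4-benzyloxy-3-methoxyphenyl)-1,3-dihydroxypropan-2-yl]oxy}-3-methoxybenzyl)dihydrofuran-2(3H)-one
Conditions: NaBH4, THF/H2O (4:1), 0 °C to rt
Reagents that add atoms: none
Why: Reductive cleavage of the N-acyl oxazolidinone: the exocyclic imide carbonyl, activated further by the α-aryloxy group, should be reduced to the primary alcohol well before the γ-lactone; C7 and C8 are not touched.

Step 11
Reactants: 18 the dibenzyl ether from step 10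
Product: 19 (3R,4R)-4-(4-{[(1R,2R)-1,3-dihydroxy-1-(4-hydroxy-3-methoxyphenyl)propan-2-yl]oxy}-3-methoxybenzyl)-3-(4-hydroxy-3-methoxybenzyl)dihydrofuran-2(3H)-one (CNP0144301.3)
Conditions: H2 (1 atm), 10% Pd/C, EtOAc/EtOH, rt, stopped after uptake of two equivalents
Reagents that add atoms: none
Why: Catalytic hydrogenolysis of the two benzyl aryl ethers under neutral conditions should be much faster than cleavage of the benzylic C7–OH or of the alkyl aryl ether, so both phenols are freed with all four stereocentres intact.

Compound list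
1 | eugenol (4-allyl-2-methoxyphenol) | C=CCc1ccc(O)c(OC)c1 | starting material
2 | tert-butyl(4-allyl-2-methoxyphenoxy)dimethylsilane | C=CCc1ccc(O[Si](C)(C)C(C)(C)C)c(OC)c1 | intermediate
3 | rac-2,2-dichloro-3-[4-(tert-butyldimethylsilyloxy)-3-methoxybenzyl]cyclobutan-1-one | O=C1CC(Cc2ccc(O[Si](C)(C)C(C)(C)C)c(OC)c2)C1(Cl)Cl | intermediate
4 | 3-[4-(tert-butyldimethylsilyloxy)-3-methoxybenzyl]cyclobutan-1-one | O=C1CC(Cc2ccc(O[Si](C)(C)C(C)(C)C)c(OC)c2)C1 | intermediate
5 | Criegee peroxyhemiketal of 4 with mCPBA (scandium-bound in the flask, drawn neutral) | OC1(OOC(=O)c2cccc(Cl)c2)CC(Cc2ccc(O[Si](C)(C)C(C)(C)C)c(OC)c2)C1 | intermediate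
6 | (R)-4-[4-(tert-butyldimethylsilyloxy)-3-methoxybenzyl]dihydrofuran-2(3H)-one | C1C(=O)OC[C@@H]1Cc1ccc(O[Si](C)(C)C(C)(C)C)c(OC)c1 | intermediate
7 | 4-benzyloxy-3-methoxybenzyl alcohol | OCc1ccc(OCc2ccccc2)c(OC)c1 | starting material
8 | 4-benzyloxy-3-methoxybenzyl bromide | BrCc1ccc(OCc2ccccc2)c(OC)c1 | intermediate
9 | lithium enolate of lactone 6 | C1=C(O[Li])OC[C@@H]1Cc1ccc(O[Si](C)(C)C(C)(C)C)c(OC)c1 | intermediate
10 | (3R,4R)-3-(4-benzyloxy-3-methoxybenzyl)-4-[4-(tert-butyldimethylsilyloxy)-3-methoxybenzyl]dihydrofuran-2(3H)-one | COc1cc(C[C@H]2C(=O)OC[C@@H]2Cc2ccc(O[Si](C)(C)C(C)(C)C)c(OC)c2)ccc1OCc1ccccc1 | intermediate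
11 | (3R,4R)-3-(4-benzyloxy-3-methoxybenzyl)-4-(4-hydroxy-3-methoxybenzyl)dihydrofuran-2(3H)-one | COc1cc(C[C@H]2C(=O)OC[C@@H]2Cc2ccc(O)c(OC)c2)ccc1OCc1ccccc1 | intermediate
12 | (S)-4-benzyl-3-(chloroacetyl)oxazolidin-2-one | O=C(CCl)N1[C@@H](Cc2ccccc2)COC1=O | starting material
13 | (S)-4-benzyl-3-(aryloxyacetyl)oxazolidin-2-one carrying the (3R,4R)-lactone on the aryl group | COc1cc(C[C@H]2C(=O)OC[C@@H]2Cc2ccc(OCC(=O)N3[C@@H](Cc4ccccc4)COC3=O)c(OC)c2)ccc1OCc1ccccc1 | intermediate
14 | 4-benzyloxy-3-methoxybenzaldehyde (O-benzylvanillin) | O=Cc1ccc(OCc2ccccc2)c(OC)c1 | starting material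
15 | (Z)-dibutylboron enolate of 13 | COc1cc(C[C@H]2C(=O)OC[C@@H]2Cc2ccc(O/C=C(\OB(CCCC)CCCC)N3[C@@H](Cc4ccccc4)COC3=O)c(OC)c2)ccc1OCc1ccccc1 | intermediate
16 | dibutylboron aldolate (O-borinate of 17) | COc1cc(C[C@H]2C(=O)OC[C@@H]2Cc2ccc(O[C@H](C(=O)N3[C@@H](Cc4ccccc4)COC3=O)[C@H](OB(CCCC)CCCC)c3ccc(OCc4ccccc4)c(OC)c3)c(OC)c2)ccc1OCc1ccccc1 | intermediate
17 | (S)-4-benzyl-3-[(2S,3R)-2-aryloxy-3-(4-benzyloxy-3-methoxyphenyl)-3-hydroxypropanoyl]oxazolidin-2-one | COc1cc(C[C@H]2C(=O)OC[C@@H]2Cc2ccc(O[C@H](C(=O)N3[C@@H](Cc4ccccc4)COC3=O)[C@H](O)c3ccc(OCc4ccccc4)c(OC)c3)c(OC)c2)ccc1OCc1ccccc1 | intermediate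
18 | di-O-benzyl ether of the target, (3R,4R) and (7R,8R) | COc1cc(C[C@H]2C(=O)OC[C@@H]2Cc2ccc(O[C@H](CO)[C@H](O)c3ccc(OCc4ccccc4)c(OC)c3)c(OC)c2)ccc1OCc1ccccc1 | intermediate
19 | CNP0144301.3, (3R,4R)-4-(4-{[(1R,2R)-1,3-dihydroxy-1-(4-hydroxy-3-methoxyphenyl)propan-2-yl]oxy}-3-methoxybenzyl)-3-(4-hydroxy-3-methoxybenzyl)dihydrofuran-2(3H)-one | COc1cc(C[C@H]2C(=O)OC[C@@H]2Cc2ccc(O[C@H](CO)[C@H](O)c3ccc(O)c(OC)c3)c(OC)c2)ccc1O | target

Total step count: 11. Longest linear sequence: 10 steps (steps 1–4 and 6–11, from eugenol); step 5 is a one-step side branch.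

Steps most likely to fail

1. Step 4. The process at risk is insufficient discrimination between the two enantiotopic CH2 groups, because the aryl group sits one CH2 further from the carbonyl than in 3-aryl cyclobutanones. The fallback moves stereocontrol from the catalyst to a covalently bound auxiliary. It sets out from 4: ketalisation with one enantiomer of anti-pentane-2,4-diol (TsOH cat., benzene, reflux, water removal) would give spiro ketal F1. Treatment of F1 with mCPBA and SnCl4 in CH2Cl2 at −100 °C should open the ketal to an oxocarbenium ion, add the peracid and let one of the now diastereotopic CH2 groups migrate. This would release the diol and return to the route at lactone 6. The diol enantiomer that leads to the R lactone would be fixed in a test run.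

2. Step 8. The process at risk is acyl transfer, that is attack of the phenoxide at the exocyclic imide carbonyl with loss of the auxiliary, in competition with displacement of halide. The fallback builds the glycolate first and attaches the auxiliary by N-acylation. It sets out from 11: alkylation with tert-butyl bromoacetate (K2CO3, acetone) would give tert-butyl aryloxyacetate F2, and TFA in CH2Cl2 would give aryloxyacetic acid F3. Pivaloyl chloride and Et3N in THF at −20 °C would give mixed pivalic anhydride F4, and (S)-4-benzyloxazolidin-2-one with LiCl at rt would then give imide 13, where the route resumes.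

3. Step 10. The process at risk is over-reduction, that is hydride attack on the lactone carbonyl in competition with the imide, or retro-aldol cleavage under the basic aqueous conditions. The fallback separates auxiliary removal from reduction. It sets out from 17: LiOH/H2O2 in THF/H2O at 0 °C, sulfite quench and acidification (which re-closes any opened lactone) would give α-aryloxy-β-hydroxy acid F5 and free the auxiliary. BH3·SMe2 in THF (0 °C to rt) reduces carboxylic acids much faster than lactones and should give diol 18, where the route resumes.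

Further compounds
F1 | step 4 | trans-6,8-dimethyl-2-[4-(tert-butyldimethylsilyloxy)-3-methoxybenzyl]-5,9-dioxaspiro[3.5]nonane (ketal of 4 with anti-pentane-2,4-diol; hand of the diol not drawn) | CC1CC(C)OC2(CC(Cc3ccc(O[Si](C)(C)C(C)(C)C)c(OC)c3)C2)O1
F2 | step 8 | tert-butyl aryloxyacetate of phenol 11 | COc1cc(C[C@H]2C(=O)OC[C@@H]2Cc2ccc(OCC(=O)OC(C)(C)C)c(OC)c2)ccc1OCc1ccccc1
F3 | step 8 | aryloxyacetic acid of phenol 11 | COc1cc(C[C@H]2C(=O)OC[C@@H]2Cc2ccc(OCC(=O)O)c(OC)c2)ccc1OCc1ccccc1
F4 | step 8 | mixed pivalic anhydride of F3 | COc1cc(C[C@H]2C(=O)OC[C@@H]2Cc2ccc(OCC(=O)OC(=O)C(C)(C)C)c(OC)c2)ccc1OCc1ccccc1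
F5 | step 10 | (2S,3R)-2-aryloxy-3-(4-benzyloxy-3-methoxyphenyl)-3-hydroxypropanoic acid (aryl as in 13) | COc1cc(C[C@H]2C(=O)OC[C@@H]2Cc2ccc(O[C@H](C(=O)O)[C@H](O)c3ccc(OCc4ccccc4)c(OC)c3)c(OC)c2)ccc1OCc1ccccc1
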